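**Strategy.** Everything rests on opening the ten-membered carbocycle (C1–C10, briarane numbering) at C3=C4. The 2-substituted 1,3-diene C3=C4–C5(=C16H2) embedded in this ring is the retron of an endo-mode ring-closing enyne metathesis: one operation closes the ring, makes the Z C3=C4 alkene and the exocyclic C5=C16 methylene, and thereby turns a robust propargylic chloride at C6 into the allylic one. The precursor is a seco-compound with a C2 vinyl group and a terminal C4≡C5 alkyne, in which the cyclohexane and the γ-lactone, all nine stereocentres and the three acetates are already in place.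

Key step: step 20

Numbering used throughout (briarane): C1 quaternary ring-fusion carbon (C15 methyl), C2 CH(OAc), C3=C4, C5(=C16H2), C6 (Cl), C7 (lactone O–CH), C8 (C–OH), C9 CH(OAc), C10 ring-fusion CH, C11(=C20H2), C12, C13 CH(OAc), C14; lactone C17 (CH–C18H3) and C19 (C=O).

Assumption: the absolute sense of the two catalyst-controlled steps (2 and 15) is not predicted here; the ligand antipode ((DHQD)2PHAL or (DHQ)2PHAL; (R)- or (S)-BINOL) that gives the drawn product is meant.

Remark: lactol 15 is expected as an anomeric mixture; one anomer is drawn and the centre disappears in step 10.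

## Route

Step 1
Reactants: 1 benzoic acid; 2 iodomethane
Product: 4 1-methylcyclohexa-2,5-diene-1-carboxylic acid, via Birch dianion 3 (not isolated)
Conditions: Li (3 equiv), NH3 (l), THF, −78 °C; then MeI; aq. HCl work-up
Reagents that add atoms: none
Why: Birch reduction–alkylation: the dissolving metal reduces the benzoate to the carboxylate-stabilised 1,4-dihydro dianion 3, which is methylated at the ipso carbon to give the mirror-symmetric diene acid with the quaternary C1 in place.

Step 2
Reactants: 4 1-methylcyclohexa-2,5-diene-1-carboxylic acid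
Product: 5 (1S,5S,8S)-8-bromo-1-methyl-6-oxabicyclo[3.2.1]oct-2-en-7-one
Conditions: N-bromosuccinimide, (DHQD)2PHAL (10 mol%), CHCl3/hexane, −40 °C
Reagents that add atoms: N-bromosuccinimide, O=C1CCC(=O)N1Br
Why: Catalytic enantioselective desymmetrising bromolactonisation (halolactonisation): the cinchona catalyst delivers bromine to one of the two enantiotopic alkenes and the carboxylate closes the bridged γ-lactone on C13, necessarily cis to C2 and anti to bromine, so C1 and C13 are set together.

Step 3
Reactants: 5 bromolactone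
Product: 6 (1S,5S)-1-methyl-6-oxabicyclo[3.2.1]oct-2-en-7-one
Conditions: Bu3SnH, AIBN (cat.), benzene, 80 °C
Reagents that add atoms: none
Why: Radical hydrodebromination (tin hydride chain reduction) removes the auxiliary bromine at C14 without touching the lactone or the alkene.

Step 4
Reactants: 6 bicyclic lactone
Product: 7 (1R,2R,3R,5R)-2-bromo-3-hydroxy-1-methyl-6-oxabicyclo[3.2.1]octan-7-one
Conditions: N-bromosuccinimide, acetone/H2O, 0 °C
Reagents that add atoms: N-bromosuccinimide, O=C1CCC(=O)N1Br; water, O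
Why: Bromohydrin formation: the bromonium ion forms on the alkene face opposite the lactone bridge and water opens it trans-diaxially at C11, the carbon remote from the quaternary acyl-bearing C1, which places oxygen on C11 and bromine on C10.

Step 5
Reactants: 7 bromohydrin
Product: 8 (1R,2R,5R)-2-bromo-1-methyl-6-oxabicyclo[3.2.1]octane-3,7-dione
Conditions: Dess–Martin periodinane, NaHCO3, CH2Cl2, 0 °C to rt
Reagents that add atoms: none
Why: Dess–Martin oxidation converts the secondary alcohol to the C11 ketone under non-basic conditions that avoid β-elimination of the lactone oxygen.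

Step 6
Reactants: 8 α-bromo ketone
Product: 10 (1S,5R)-1-methyl-7-oxo-6-oxabicyclo[3.2.1]oct-2-en-3-yl trifluoromethanesulfonate, via lithium enolate 9 (not isolated)
Conditions: Me2CuLi, THF, −78 °C; then PhNTf2, −78 to 0 °C
Reagents that add atoms: N-phenylbis(trifluoromethanesulfonimide), O=S(=O)(N(c1ccccc1)S(=O)(=O)C(F)(F)F)C(F)(F)F
Why: Reductive enolate formation from the α-bromo ketone with the Gilman cuprate gives only the C10=C11 enolate 9, whose regiochemistry is fixed by the position of bromine and not by kinetic acidity, and O-sulfonylation traps it as the enol triflate.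

Step 7
Reactants: 10 enol triflate; 11 (trimethylsilyl)methylmagnesium chloride
Product: 12 (1S,5R)-1-methyl-3-[(trimethylsilyl)methyl]-6-oxabicyclo[3.2.1]oct-2-en-7-one
Conditions: Pd(PPh3)4 (5 mol%), THF, 0 °C to rt
Reagents that add atoms: none
Why: Kumada–Corriu cross-coupling of the enol triflate with the poorly carbonyl-reactive silylmethyl Grignard reagent installs C20 as an allylsilane without touching the neopentyl-type lactone.

Step 8
Reactants: 12 allylsilane; 13 2,2-dimethoxyacetaldehyde
Product: 14 (1S,2S,5S)-2-[(1S)-1-hydroxy-2,2-dimethoxyethyl]-1-methyl-3-methylidene-6-oxabicyclo[3.2.1]octan-7-one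
Conditions: BF3·OEt2, CH2Cl2, −78 °C
Reagents that add atoms: none
Why: Hosomi–Sakurai reaction: the aldehyde attacks C10 on the face opposite the diaxial lactone bridge (C9 trans to C2) through the open antiperiplanar transition state of an E-type γ-substituted allylsilane (syn C9/C10), and loss of silicon creates the C11=C20 methylene.

Step 9
Reactants: 14 hydroxy lactone
Product: 15 (1S,2S,5S,7R)-2-[(1S)-1-hydroxy-2,2-dimethoxyethyl]-1-methyl-3-methylidene-6-oxabicyclo[3.2.1]octan-7-ol
Conditions: DIBAL-H (2.2 equiv), CH2Cl2, −78 °C; Rochelle salt work-up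
Reagents that add atoms: none
Why: Partial hydride reduction of the lactone stops at the aluminium hemiacetal at −78 °C and gives the lactol, while the acetal is inert.

Step 10
Reactants: 15 lactol; 16 vinylmagnesium bromide
Product: 17 (1S,3S,4S)-4-[(1S)-1-hydroxy-2,2-dimethoxyethyl]-3-[(1S)-1-hydroxyprop-2-en-1-yl]-3-methyl-5-methylidenecyclohexan-1-ol
Conditions: vinylMgBr (5 equiv), THF, −78 to 0 °C; aq. NH4Cl
Reagents that add atoms: none
Why: Grignard addition to the lactol: deprotonation opens it to a magnesium-bridged hydroxy aldehyde that keeps the bicyclic shape, and vinyl adds from the exo face (the side of the one-carbon bridge C14), which should give the 2S carbinol.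

Step 11
Reactants: 17 triol
Product: 18 (1S,3S,4S)-4-[(1S)-1-acetoxy-2,2-dimethoxyethyl]-3-[(1S)-1-acetoxyprop-2-en-1-yl]-3-methyl-5-methylidenecyclohexyl acetate
Conditions: Ac2O, pyridine, DMAP (cat.), CH2Cl2, rt
Reagents that add atoms: acetic anhydride, CC(=O)OC(C)=O
Why: DMAP-catalysed acylation esterifies the three secondary hydroxyls at C2, C9 and C13 in one operation.

Step 12
Reactants: 18 triacetate acetal
Product: 19 C8 aldehyde (18 with the dimethyl acetal hydrolysed to CHO; 1S,2S,9S,10S,13S)
Conditions: aq. TFA, CH2Cl2, 0 °C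
Reagents that add atoms: water, O
Why: Acid-catalysed acetal hydrolysis unmasks the C8 aldehyde while the acetates survive, and the α-acetoxy aldehyde is used directly to avoid epimerisation at C9.

Step 13
Reactants: 19 aldehyde; 20 dimethyl (diazomethyl)phosphonate
Product: 21 C8 β-keto phosphonate (C9–C(=O)–CH2–P(O)(OMe)2; 1S,2S,9S,10S,13S)
Conditions: SnCl2 (20 mol%), CH2Cl2, rt
Reagents that add atoms: none
Why: Holmquist–Roskamp homologation: Lewis-acid-promoted addition of the diazo phosphonate to the aldehyde, 1,2-hydride shift and loss of nitrogen give the β-keto phosphonate under non-basic conditions.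

Step 14
Reactants: 21 β-keto phosphonate; 22 3-(trimethylsilyl)prop-2-ynal
Product: 23 (E)-enynone (C8 ketone, C7=C6 E-alkene, C5≡C4–SiMe3; 1S,2S,9S,10S,13S)
Conditions: LiCl, i-Pr2NEt, MeCN, rt
Reagents that add atoms: none
Why: Horner–Wadsworth–Emmons olefination under Masamune–Roush conditions (mild amine base, lithium chelate) gives the E-configured enynone without cleaving acetates.

Step 15
Reactants: 23 (E)-enynone
Product: 24 trans-(6R,7S)-epoxy ketone (1S,2S,9S,10S,13S)
Conditions: La(O-iPr)3 (10 mol%), BINOL (10 mol%), Ph3As=O (10 mol%), t-BuOOH (decane), 4 Å MS, THF, rt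
Reagents that add atoms: tert-butyl hydroperoxide, CC(C)(C)OO
Why: Catalyst-controlled nucleophilic (Weitz–Scheffer type) epoxidation of the E-enone by the lanthanum–BINOL peroxide gives the trans-(7S,6R)-epoxy ketone, and the electron-rich C2 vinyl and C11 methylene groups do not react with a nucleophilic oxidant.

Step 16
Reactants: 24 epoxy ketone; 25 N,N-dimethylpropanamide
Product: 26 (8R,17R)-β-hydroxy amide (tertiary C8–OH, C17 methyl, epoxide intact)
Conditions: 25, LDA, THF, −78 °C (Z-enolate); then 24, −78 °C; aq. NH4Cl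
Reagents that add atoms: none
Why: Aldol-type addition of the Z lithium amide enolate to the ketone: lithium chelation between the ketone and epoxide oxygens exposes the face syn to H7 (8R), and a closed chair transition state with the chelated epoxide arm axial and C9 equatorial places the methyl group syn to the hydroxyl along the C9 chain (17R).

Step 17
Reactants: 26 β-hydroxy amide
Product: 28 (6R,7R,8R,17R)-hydroxy γ-lactone with free C6–OH, via iminium lactone 27 (not isolated)
Conditions: TsOH·H2O (1.2 equiv), THF/H2O, rt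
Reagents that add atoms: water, O
Why: Acid-promoted 5-exo epoxide opening by the amide oxygen with inversion at C7 gives iminium lactone 27, which is hydrolysed to the γ-lactone and leaves the C6 hydroxyl with retained configuration, so the trans-epoxide is translated stereospecifically into the anti C6–OH/C7–O pair.

Step 18
Reactants: 28 silylalkyne lactone
Product: 29 terminal alkyne (28 without the SiMe3 group)
Conditions: Bu4NF, AcOH, THF, 0 °C
Reagents that add atoms: none
Why: Buffered fluoride-induced protodesilylation of the alkynylsilane frees the terminal alkyne while the acetates and the lactone survive.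

Step 19
Reactants: 29 propargylic alcohol
Product: 30 (6S)-propargylic chloride, the metathesis precursor (1S,2S,6S,7S,8R,9S,10S,13S,17R)
Conditions: PPh3, CCl4, MeCN, 0 °C to rt
Reagents that add atoms: tetrachloromethane, ClC(Cl)(Cl)Cl
Why: Appel reaction: the alkoxyphosphonium salt of the secondary propargylic alcohol is displaced by chloride with inversion (6R to 6S), the tertiary C8 hydroxyl being unreactive.

Step 20
Reactants: 30 enyne precursor
Product: 32 CNP0268873.2 (target), via 2-substituted buta-1,3-diene 31 (not isolated)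
Conditions: [RuCl2(=CHPh)(H2IMes)(PCy3)] (second-generation Grubbs catalyst, 15 mol%), ethene (1 atm), CH2Cl2, 40 °C; then argon purge, toluene (1 mM), 80 °C
Reagents that add atoms: ethene, C=C
Why: The ruthenium methylidene formed under ethene adds to the terminal C4≡C5 alkyne (cross enyne metathesis) to give the 2-substituted butadiene 31, whose monosubstituted vinyl group then undergoes ring-closing metathesis with the C2 vinyl group and expels ethene; the closest known reaction type is ethene-mediated macrocyclic endo-mode ring-closing enyne metathesis. The ten-membered ring is closed by forming the C3=C4 double bond inside the ring while C5=C16 stays exocyclic (formal endo-mode enyne closure). No stereocentre is created; the C3=C4 geometry should be Z because an E-alkene conjugated to the exocyclic methylene is too strained in a ten-membered ring that carries a trans-fused cyclohexane and a cis-fused lactone. The step needs endo over exo mode (the alternative is a nine-membered 1-vinylcycloalkene), which is secured by ethene diverting the alkyne to the diene first and by the reluctance of the 1,1-disubstituted diene terminus to form a trisubstituted nine-ring alkene. It also needs chemoselectivity over the C11=C20 methylene, secured because its only closure with the C2 vinyl group would give an anti-Bredt bicyclo[3.2.1] alkene. The allylic chloride appears only in this step, so it is never exposed to the earlier nucleophiles and reductants.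

## Compound list

1 | benzoic acid | O=C(O)c1ccccc1 | starting material
2 | iodomethane | CI | starting material
3 | dilithium (cyclohexa-2,5-dien-1-ylidene)methanediolate (Birch dianion) | [Li+].[Li+].[O-]C([O-])=C1C=CCC=C1 | intermediate
4 | 1-methylcyclohexa-2,5-diene-1-carboxylic acid | CC1(C=CCC=C1)C(=O)O | intermediate
5 | (1S,5S,8S)-8-bromo-1-methyl-6-oxabicyclo[3.2.1]oct-2-en-7-one | C1C=C[C@]2(C)[C@H](Br)[C@H]1OC2=O | intermediate
6 | (1S,5S)-1-methyl-6-oxabicyclo[3.2.1]oct-2-en-7-one | C1C=C[C@]2(C)C[C@H]1OC2=O | intermediate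
7 | (1R,2R,3R,5R)-2-bromo-3-hydroxy-1-methyl-6-oxabicyclo[3.2.1]octan-7-one | C1[C@@H](O)[C@H](Br)[C@]2(C)C[C@H]1OC2=O | intermediate
8 | (1R,2R,5R)-2-bromo-1-methyl-6-oxabicyclo[3.2.1]octane-3,7-dione | C1C(=O)[C@H](Br)[C@]2(C)C[C@H]1OC2=O | intermediate
9 | lithium (1S,5R)-1-methyl-7-oxo-6-oxabicyclo[3.2.1]oct-2-en-3-olate | C1C([O-])=C[C@]2(C)C[C@H]1OC2=O.[Li+] | intermediate
10 | (1S,5R)-1-methyl-7-oxo-6-oxabicyclo[3.2.1]oct-2-en-3-yl trifluoromethanesulfonate | C1C(OS(=O)(=O)C(F)(F)F)=C[C@]2(C)C[C@H]1OC2=O | intermediate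
11 | (trimethylsilyl)methylmagnesium chloride | C[Si](C)(C)C[Mg]Cl | starting material
12 | (1S,5R)-1-methyl-3-[(trimethylsilyl)methyl]-6-oxabicyclo[3.2.1]oct-2-en-7-one | C1C(C[Si](C)(C)C)=C[C@]2(C)C[C@H]1OC2=O | intermediate
13 | 2,2-dimethoxyacetaldehyde | COC(OC)C=O | starting material
14 | (1S,2S,5S)-2-[(1S)-1-hydroxy-2,2-dimethoxyethyl]-1-methyl-3-methylidene-6-oxabicyclo[3.2.1]octan-7-one | C=C1C[C@H]2C[C@](C)(C(=O)O2)[C@H]1[C@H](O)C(OC)OC | intermediate
15 | (1S,2S,5S,7R)-2-[(1S)-1-hydroxy-2,2-dimethoxyethyl]-1-methyl-3-methylidene-6-oxabicyclo[3.2.1]octan-7-ol (lactol) | C=C1C[C@H]2C[C@](C)([C@H](O)O2)[C@H]1[C@H](O)C(OC)OC | intermediate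
16 | vinylmagnesium bromide | C=C[Mg]Br | starting material
17 | (1S,3S,4S)-4-[(1S)-1-hydroxy-2,2-dimethoxyethyl]-3-[(1S)-1-hydroxyprop-2-en-1-yl]-3-methyl-5-methylidenecyclohexan-1-ol | C=C1C[C@H](O)C[C@](C)([C@@H](O)C=C)[C@H]1[C@H](O)C(OC)OC | intermediate
18 | (1S,3S,4S)-4-[(1S)-1-acetoxy-2,2-dimethoxyethyl]-3-[(1S)-1-acetoxyprop-2-en-1-yl]-3-methyl-5-methylidenecyclohexyl acetate | C=C1C[C@H](OC(C)=O)C[C@](C)([C@@H](OC(C)=O)C=C)[C@H]1[C@H](OC(C)=O)C(OC)OC | intermediate
19 | C8 aldehyde (2,9,13-triacetate; 1S,2S,9S,10S,13S) | C=C1C[C@H](OC(C)=O)C[C@](C)([C@@H](OC(C)=O)C=C)[C@H]1[C@H](OC(C)=O)C=O | intermediate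
20 | dimethyl (diazomethyl)phosphonate | COP(=O)(OC)C=[N+]=[N-] | starting material
21 | C8 β-keto phosphonate (1S,2S,9S,10S,13S) | C=C1C[C@H](OC(C)=O)C[C@](C)([C@@H](OC(C)=O)C=C)[C@H]1[C@H](OC(C)=O)C(=O)CP(=O)(OC)OC | intermediate
22 | 3-(trimethylsilyl)prop-2-ynal | C[Si](C)(C)C#CC=O | starting material
23 | (E)-enynone (1S,2S,9S,10S,13S) | C=C1C[C@H](OC(C)=O)C[C@](C)([C@@H](OC(C)=O)C=C)[C@H]1[C@H](OC(C)=O)C(=O)/C=C/C#C[Si](C)(C)C | intermediate
24 | trans-(6R,7S)-epoxy ketone (1S,2S,9S,10S,13S) | C=C1C[C@H](OC(C)=O)C[C@](C)([C@@H](OC(C)=O)C=C)[C@H]1[C@H](OC(C)=O)C(=O)[C@H]1O[C@@H]1C#C[Si](C)(C)C | intermediate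
25 | N,N-dimethylpropanamide | CCC(=O)N(C)C | starting material
26 | (8R,17R)-β-hydroxy amide with (6R,7S)-epoxide | C=C1C[C@H](OC(C)=O)C[C@](C)([C@@H](OC(C)=O)C=C)[C@H]1[C@H](OC(C)=O)[C@](O)([C@@H](C)C(=O)N(C)C)[C@H]1O[C@@H]1C#C[Si](C)(C)C | intermediate
27 | iminium lactone tosylate (C19=N+Me2, lactone O on C7) | C=C1C[C@H](OC(C)=O)C[C@](C)([C@@H](OC(C)=O)C=C)[C@H]1[C@H](OC(C)=O)[C@]1(O)[C@@H](C)C(=[N+](C)C)O[C@@H]1[C@H](O)C#C[Si](C)(C)C.Cc1ccc(cc1)S(=O)(=O)[O-] | intermediate
28 | (6R,7R,8R,17R)-hydroxy γ-lactone, trimethylsilylalkyne | C=C1C[C@H](OC(C)=O)C[C@](C)([C@@H](OC(C)=O)C=C)[C@H]1[C@H](OC(C)=O)[C@]1(O)[C@@H](C)C(=O)O[C@@H]1[C@H](O)C#C[Si](C)(C)C | intermediate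
29 | (6R,7R,8R,17R)-hydroxy γ-lactone, terminal alkyne | C=C1C[C@H](OC(C)=O)C[C@](C)([C@@H](OC(C)=O)C=C)[C@H]1[C@H](OC(C)=O)[C@]1(O)[C@@H](C)C(=O)O[C@@H]1[C@H](O)C#C | intermediate
30 | (6S)-propargylic chloride, enyne precursor (1S,2S,6S,7S,8R,9S,10S,13S,17R) | C=C1C[C@H](OC(C)=O)C[C@](C)([C@@H](OC(C)=O)C=C)[C@H]1[C@H](OC(C)=O)[C@]1(O)[C@@H](C)C(=O)O[C@@H]1[C@@H](Cl)C#C | intermediate
31 | 2-substituted buta-1,3-diene (C5(=C16H2)–C4H=CH2) | C=C1C[C@H](OC(C)=O)C[C@](C)([C@@H](OC(C)=O)C=C)[C@H]1[C@H](OC(C)=O)[C@]1(O)[C@@H](C)C(=O)O[C@@H]1[C@@H](Cl)C(=C)C=C | intermediate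
32 | CNP0268873.2 | C=C1C[C@H](OC(C)=O)C[C@]2(C)[C@@H](OC(C)=O)/C=C\C(=C)[C@H](Cl)[C@H]3OC(=O)[C@H](C)[C@@]3(O)[C@@H](OC(C)=O)[C@@H]12 | target

## Count and risks

Total step count: 20. Longest linear sequence: 20 steps (benzoic acid to the target).

Three steps most likely to fail:

1. Step 20 (key step). The strained ten-membered ring may not close: exo-mode closure to a nine-membered ring, oligomerisation or E/Z mixtures can take over, and the free tertiary hydroxyl may slow the catalyst. Fallback: set out from 30 and separate the two events. Cross enyne metathesis with ethene alone (same ruthenium catalyst, 1 atm, rt) gives the isolated diene 31. Silylation of the C8 hydroxyl (TMSOTf, 2,6-lutidine) gives the trimethylsilyl ether of the diene F1. Diene–ene ring-closing metathesis with the more active molybdenum alkylidene Mo(=CHCMe2Ph)(=N-2,6-i-Pr2C6H3)[OCMe(CF3)2]2 under reduced pressure gives the 8-O-trimethylsilyl macrocycle F2. HF·pyridine then returns to 32.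

2. Step 16. Facial selectivity at C8 and simple selectivity at C17 may erode if chelation is incomplete, and the strongly basic enolate may attack the acetates. Fallback: set out from 24 and use a Lewis-acid-mediated Mukaiyama-type addition with no free enolate. The (Z)-O-trimethylsilyl ketene N,O-acetal of 25 with MgBr2·OEt2 (chelation of ketone and epoxide oxygens) in CH2Cl2 at −78 °C should give the 8-O-trimethylsilyl ether of the hydroxy amide F3. Mild aqueous acid then returns to 26.

3. Step 15. Catalyst control may be overridden by the neighbouring C9 stereocentre, and the basic lanthanum alkoxide may epimerise C9 or transesterify acetates. Fallback: set out from 23 and move the asymmetric step to the alcohol oxidation level. Corey–Bakshi–Shibata reduction (oxazaborolidine antipode chosen for this epimer) gives the (8S)-allylic alcohol F4. Matched Sharpless epoxidation (Ti(O-iPr)4, diisopropyl tartrate, t-BuOOH, 4 Å MS, −20 °C) gives the erythro-(6R,7R)-epoxy alcohol F5. Dess–Martin oxidation then returns to 24.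

Further compounds
F1 | step 20 | 8-O-trimethylsilyl ether of diene 31 | C=C1C[C@H](OC(C)=O)C[C@](C)([C@@H](OC(C)=O)C=C)[C@H]1[C@H](OC(C)=O)[C@]1(O[Si](C)(C)C)[C@@H](C)C(=O)O[C@@H]1[C@@H](Cl)C(=C)C=C
F2 | step 20 | 8-O-trimethylsilyl ether of the target macrocycle | C=C1C[C@H](OC(C)=O)C[C@]2(C)[C@@H](OC(C)=O)/C=C\C(=C)[C@H](Cl)[C@H]3OC(=O)[C@H](C)[C@@]3(O[Si](C)(C)C)[C@@H](OC(C)=O)[C@@H]12
F3 | step 16 | 8-O-trimethylsilyl ether of hydroxy amide 26 | C=C1C[C@H](OC(C)=O)C[C@](C)([C@@H](OC(C)=O)C=C)[C@H]1[C@H](OC(C)=O)[C@](O[Si](C)(C)C)([C@@H](C)C(=O)N(C)C)[C@H]1O[C@@H]1C#C[Si](C)(C)C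
F4 | step 15 | (8S)-allylic alcohol from enynone 23 | C=C1C[C@H](OC(C)=O)C[C@](C)([C@@H](OC(C)=O)C=C)[C@H]1[C@H](OC(C)=O)[C@@H](O)/C=C/C#C[Si](C)(C)C
F5 | step 15 | erythro-(6R,7R)-epoxy alcohol | C=C1C[C@H](OC(C)=O)C[C@](C)([C@@H](OC(C)=O)C=C)[C@H]1[C@H](OC(C)=O)[C@@H](O)[C@H]1O[C@@H]1C#C[Si](C)(C)C
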